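The lactone oxygen on C3 of the isochromanone ring is treated as the oxidation product of a C3–B bond. This turns the bond between ring carbon C3 and the first side-chain methylene C1′ into one that a stereospecific 1,2-metallate shift can make. In one operation the side-chain Grignard reagent adds to boron of an (R)-α-chloroboronic ester, its CH2 group migrates to C3 with inversion, peroxide replaces boron by oxygen with retention, and the C3 alkoxide closes the δ-lactone onto the ortho ester. The precursor is an open-chain orsellinate carrying chlorine and an (S,S)-dicyclohexylethanediol boronate on the future C3; the side-chain carbinol comes from a resolved epoxide.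

Key step: step 7

Remark: ring positions follow isochroman-1-one numbering (C1 carbonyl, O2, C3, C4) and the side chain is numbered C1′–C11′ from the ring, so the target is (3R,6′S). The (S,S)-diol is assumed to give the (R)-chloro boronate and the (S,S)-(salen)Co catalyst to leave the (S)-epoxide; both senses are written from memory of the usual rules.

Step 1
Reactants: 1 methyl 2,4-dihydroxy-6-methylbenzoate (methyl orsellinate)
Product: 2 methyl 2,4-bis(benzyloxy)-6-methylbenzoate
Conditions: BnBr, K2CO3, DMF, 60 °C
Reagents that add atoms: benzyl bromide, BrCc1ccccc1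
Why: Williamson ether synthesis in which carbonate in warm DMF should alkylate both phenols, including the hydrogen-bonded ortho one, while the hindered methyl ester is untouched.

Step 2
Reactants: 3 (1S,2S)-1,2-dicyclohexylethane-1,2-diol [(S,S)-DICHED]
Product: 5 (4S,5S)-4,5-dicyclohexyl-2-(dichloromethyl)-1,3,2-dioxaborolane, via diisopropyl (dichloromethyl)boronate 4 (not isolated)
Conditions: CH2Cl2, n-BuLi, THF, −100 °C; B(OiPr)3, −100 °C → rt; HCl (Et2O); then 3, Et2O, MgSO4, rt
Reagents that add atoms: dichloromethane, ClCCl; triisopropyl borate, CC(C)OB(OC(C)C)OC(C)C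
Why: Borylation of (dichloromethyl)lithium followed by transesterification with the diol (preparation of a Matteson dichloromethylboronate) should give a C2-symmetric dioxaborolane whose two boron faces are equivalent, and no new stereocentre is formed.

Step 3
Reactants: 2 methyl 2,4-bis(benzyloxy)-6-methylbenzoate; 5 (4S,5S)-4,5-dicyclohexyl-2-(dichloromethyl)-1,3,2-dioxaborolane
Product: 8 methyl 2,4-bis(benzyloxy)-6-{(2R)-2-chloro-2-[(4S,5S)-4,5-dicyclohexyl-1,3,2-dioxaborolan-2-yl]ethyl}benzoate, via benzylic lithium species 6 (not isolated), via lithium borate complex 7 (not isolated)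
Conditions: LDA, THF, −78 °C; cannulated into 5, THF, −78 °C; ZnCl2 (Et2O), −78 °C → rt; aq. NH4Cl
Reagents that add atoms: none
Why: Lateral lithiation of the ortho-toluate gives a benzylic anion that adds to boron, and ZnCl2-promoted 1,2-migration of the benzyl group with loss of one diastereotopic chloride (Matteson insertion with a chiral dichloromethylboronate) should set the chlorine-bearing carbon as R under control of the (S,S)-diol.

Step 4
Reactants: 9 rac-2-pentyloxirane (1,2-epoxyheptane)
Product: 10 (S)-2-pentyloxirane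
Conditions: (S,S)-(salen)Co(III)OAc (0.5 mol %), H2O (0.55 equiv), neat, 0 °C → rt; distillation
Reagents that add atoms: none
Why: Jacobsen hydrolytic kinetic resolution, in which the chiral cobalt salen catalyst should hydrolyse the (R)-epoxide selectively and leave the (S)-epoxide that carries the future C6′ configuration.

Step 5
Reactants: 10 (S)-2-pentyloxirane
Product: 11 (S)-1-chloroundecan-6-ol
Conditions: Cl(CH2)4MgBr (from 1-bromo-4-chlorobutane, Mg, THF, 0–20 °C), CuI (10 mol %), THF, −40 → −10 °C; aq. NH4Cl
Reagents that add atoms: 1-bromo-4-chlorobutane (used as 4-chlorobutylmagnesium bromide), ClCCCCBr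
Why: Copper-catalysed Grignard opening of the terminal epoxide at its CH2 terminus (SN2) leaves the stereocentre untouched, and magnesium inserts into C–Br in preference to C–Cl so that the chloride survives as the later Grignard handle.

Step 6
Reactants: 11 (S)-1-chloroundecan-6-ol
Product: 12 (S)-6-(benzyloxy)-1-chloroundecane
Conditions: BnOC(=NH)CCl3, TfOH (cat.), CH2Cl2/cyclohexane, 0 °C → rt
Reagents that add atoms: benzyl 2,2,2-trichloroacetimidate, N=C(OCc1ccccc1)C(Cl)(Cl)Cl
Why: Acid-catalysed O-benzylation with the trichloroacetimidate avoids an alkoxide that could displace the primary chloride, and the carbinol C–O bond is not broken, so the configuration is kept.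

Step 7
Reactants: 12 (S)-6-(benzyloxy)-1-chloroundecane; 8 methyl 2,4-bis(benzyloxy)-6-{(2R)-2-chloro-2-[(4S,5S)-4,5-dicyclohexyl-1,3,2-dioxaborolan-2-yl]ethyl}benzoate
Product: 17 (R)-6,8-bis(benzyloxy)-3-[(S)-6-(benzyloxy)undecyl]isochroman-1-one, via Grignard reagent 13 (not isolated), via chloromagnesium borate complex 14 (not isolated), via secondary alkylboronic ester 15 (not isolated), via hydroxy ester 16 (not isolated)
Conditions: 12, Mg, I2 (cat.), THF, 50 °C; then 8 (limiting), THF, −78 °C → rt, 16 h; then 3 M NaOH, 30% H2O2, 0 °C → rt; then 1 M HCl, rt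
Reagents that add atoms: hydrogen peroxide, OO
Why: Grignard reagent 13 adds to the Lewis-acidic boron of 8 to give borate 14, in which the side-chain CH2 migrates from boron to the neighbouring carbon anti-periplanar to C–Cl and expels chloride, forming the C3–C1′ bond with inversion; alkaline peroxide then replaces boron by oxygen with retention and the C3 alkoxide attacks the ortho methyl ester. The closest known reaction type is the Matteson asymmetric homologation (Grignard displacement on an α-chloro boronic ester of a chiral diol) followed by boronate oxidation and lactonisation. The δ-lactone of the isochromanone closes by 6-exo-trig acyl substitution of the C3 oxygen on the ester carbonyl with loss of methanol. The new stereocentre C3 should be R because the R chloride set by the (S,S)-diol in step 3 is transferred by stereospecific inversion and then retention, while C6′ is a spectator. The step needs attack at boron instead of at the ester or the benzylic C–H, carbon and not oxygen migration, and no chloride-induced epimerisation; these should be secured by the high electrophilicity of the boronic ester at −78 °C, the doubly ortho-substituted ester, a near-stoichiometric charge of 13 and prompt use of 8.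

Step 8
Reactants: 17 (R)-6,8-bis(benzyloxy)-3-[(S)-6-(benzyloxy)undecyl]isochroman-1-one
Product: 18 (R)-6,8-dihydroxy-3-[(S)-6-hydroxyundecyl]isochroman-1-one
Conditions: H2 (1 atm), 10% Pd/C, EtOAc/MeOH, rt
Reagents that add atoms: none
Why: Catalytic hydrogenolysis should cleave the two aryl benzyl ethers and the secondary alkyl benzyl ether, while the homobenzylic lactone C3–O bond and both stereocentres are unaffected.

Compound list
1 | methyl 2,4-dihydroxy-6-methylbenzoate (methyl orsellinate) | COC(=O)c1c(C)cc(O)cc1O | starting material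
2 | methyl 2,4-bis(benzyloxy)-6-methylbenzoate | COC(=O)c1c(C)cc(OCc2ccccc2)cc1OCc1ccccc1 | intermediate
3 | (1S,2S)-1,2-dicyclohexylethane-1,2-diol | O[C@@H](C1CCCCC1)[C@@H](O)C1CCCCC1 | starting material
4 | diisopropyl (dichloromethyl)boronate | CC(C)OB(OC(C)C)C(Cl)Cl | intermediate
5 | (4S,5S)-4,5-dicyclohexyl-2-(dichloromethyl)-1,3,2-dioxaborolane | ClC(Cl)B1O[C@@H](C2CCCCC2)[C@H](C2CCCCC2)O1 | intermediate
6 | [3,5-bis(benzyloxy)-2-(methoxycarbonyl)benzyl]lithium | COC(=O)c1c(C[Li])cc(OCc2ccccc2)cc1OCc1ccccc1 | intermediate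
7 | lithium (4S,5S)-2-[3,5-bis(benzyloxy)-2-(methoxycarbonyl)benzyl]-4,5-dicyclohexyl-2-(dichloromethyl)-1,3,2-dioxaborolan-2-uide | [Li+].COC(=O)c1c(C[B-]2(C(Cl)Cl)O[C@@H](C3CCCCC3)[C@H](C3CCCCC3)O2)cc(OCc2ccccc2)cc1OCc1ccccc1 | intermediate
8 | methyl 2,4-bis(benzyloxy)-6-{(2R)-2-chloro-2-[(4S,5S)-4,5-dicyclohexyl-1,3,2-dioxaborolan-2-yl]ethyl}benzoate | COC(=O)c1c(C[C@H](Cl)B2O[C@@H](C3CCCCC3)[C@H](C3CCCCC3)O2)cc(OCc2ccccc2)cc1OCc1ccccc1 | intermediate
9 | rac-2-pentyloxirane (1,2-epoxyheptane) | CCCCCC1CO1 | starting material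
10 | (S)-2-pentyloxirane | CCCCC[C@H]1CO1 | intermediate
11 | (S)-1-chloroundecan-6-ol | CCCCC[C@H](O)CCCCCCl | intermediate
12 | (S)-6-(benzyloxy)-1-chloroundecane | CCCCC[C@H](OCc1ccccc1)CCCCCCl | intermediate
13 | [(6S)-6-(benzyloxy)undecyl]magnesium chloride | CCCCC[C@H](OCc1ccccc1)CCCCC[Mg]Cl | intermediate
14 | chloromagnesium (4S,5S)-2-[(6S)-6-(benzyloxy)undecyl]-2-{(1R)-2-[3,5-bis(benzyloxy)-2-(methoxycarbonyl)phenyl]-1-chloroethyl}-4,5-dicyclohexyl-1,3,2-dioxaborolan-2-uide | Cl[Mg+].COC(=O)c1c(C[C@H](Cl)[B-]2(CCCCC[C@@H](OCc3ccccc3)CCCCC)O[C@@H](C3CCCCC3)[C@H](C3CCCCC3)O2)cc(OCc2ccccc2)cc1OCc1ccccc1 | intermediate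
15 | methyl 2,4-bis(benzyloxy)-6-{(2R,8S)-8-(benzyloxy)-2-[(4S,5S)-4,5-dicyclohexyl-1,3,2-dioxaborolan-2-yl]tridecyl}benzoate | COC(=O)c1c(C[C@@H](CCCCC[C@@H](OCc2ccccc2)CCCCC)B2O[C@@H](C3CCCCC3)[C@H](C3CCCCC3)O2)cc(OCc2ccccc2)cc1OCc1ccccc1 | intermediate
16 | methyl 2,4-bis(benzyloxy)-6-[(2R,8S)-8-(benzyloxy)-2-hydroxytridecyl]benzoate | COC(=O)c1c(C[C@H](O)CCCCC[C@@H](OCc2ccccc2)CCCCC)cc(OCc2ccccc2)cc1OCc1ccccc1 | intermediate
17 | (R)-6,8-bis(benzyloxy)-3-[(S)-6-(benzyloxy)undecyl]isochroman-1-one | CCCCC[C@H](OCc1ccccc1)CCCCC[C@@H]1Cc2cc(OCc3ccccc3)cc(OCc3ccccc3)c2C(=O)O1 | intermediate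
18 | (R)-6,8-dihydroxy-3-[(S)-6-hydroxyundecyl]isochroman-1-one | CCCCC[C@H](O)CCCCC[C@@H]1Cc2cc(O)cc(O)c2C(=O)O1 | target

Total step count: 8. Longest linear sequence: 5 steps (steps 4, 5, 6, 7, 8); the arene branch (steps 1, 3) and the reagent branch (step 2) join it at steps 7 and 3.

Steps most likely to fail

Step 3. The ester-stabilised benzylic anion may bind boron reversibly or through oxygen and self-condense on warming before the 1,2-shift occurs, and chloride may epimerise the new C–Cl centre. The fallback sets out from 2 and comes back to the route at 8. Anion 6 is quenched at −78 °C with trimethyl borate and then anhydrous HCl, a simple C-borylation that needs no migration, to give methyl 2,4-bis(benzyloxy)-6-[(dimethoxyboranyl)methyl]benzoate F1. This is transesterified in the same flask with diol 3 to the isolable methyl 2,4-bis(benzyloxy)-6-{[(4S,5S)-4,5-dicyclohexyl-1,3,2-dioxaborolan-2-yl]methyl}benzoate F2. Classical Matteson homologation of this benzylboronic ester with preformed (dichloromethyl)lithium (THF, −100 °C) and ZnCl2 should then give 8 through borate 7, now formed in the absence of free benzylic anion.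

Step 7. The Grignard reagent may attack the ester or deprotonate the acidified benzylic CH2 with loss of HCl, and a slow migration would allow epimerisation at the chlorine-bearing carbon. The fallback sets out from 8 and 12 and comes back at 17. Buffered sodium perborate oxidation of 8 (oxidation of an α-chloro boronic ester to the aldehyde) gives methyl 2,4-bis(benzyloxy)-6-(2-oxoethyl)benzoate F3. Grignard reagent 13 is transmetalated with ZnCl2 (0.5 equiv) and freed from magnesium salts with 1,4-dioxane to give bis[(6S)-6-(benzyloxy)undecyl]zinc F4. Catalytic enantioselective addition of this dialkylzinc to the aldehyde [Ti(OiPr)4, (1S,2S)-N,N′-bis(trifluoromethanesulfonyl)cyclohexane-1,2-diamine (cat.), toluene, −20 °C; ligand enantiomer chosen for Re-face delivery] forms the same C3–C1′ bond by carbonyl addition. Hydroxy ester 16 formed this way should lactonise on acidic work-up (TsOH) to 17.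

Step 5. Wurtz-type coupling or cyclisation of the chloro Grignard reagent and halide opening of the epoxide by magnesium salts may erode the chain-extension. The fallback sets out from 10 and comes back at 12, carrying C1′ as a silyl ether and introducing chloride last. Copper-catalysed opening of 10 with the Grignard reagent of (4-bromobutoxy)(tert-butyl)dimethylsilane gives (S)-1-[(tert-butyldimethylsilyl)oxy]undecan-6-ol F5. Benzylation (NaH, BnBr, DMF) gives {[(6S)-6-(benzyloxy)undecyl]oxy}(tert-butyl)dimethylsilane F6. Desilylation with TBAF gives (S)-6-(benzyloxy)undecan-1-ol F7, and an Appel reaction (PPh3, CCl4) gives 12.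

Further compounds
F1 | step 3 | methyl 2,4-bis(benzyloxy)-6-[(dimethoxyboranyl)methyl]benzoate | COC(=O)c1c(CB(OC)OC)cc(OCc2ccccc2)cc1OCc1ccccc1
F2 | step 3 | methyl 2,4-bis(benzyloxy)-6-{[(4S,5S)-4,5-dicyclohexyl-1,3,2-dioxaborolan-2-yl]methyl}benzoate | COC(=O)c1c(CB2O[C@@H](C3CCCCC3)[C@H](C3CCCCC3)O2)cc(OCc2ccccc2)cc1OCc1ccccc1
F3 | step 7 | methyl 2,4-bis(benzyloxy)-6-(2-oxoethyl)benzoate | COC(=O)c1c(CC=O)cc(OCc2ccccc2)cc1OCc1ccccc1
F4 | step 7 | bis[(6S)-6-(benzyloxy)undecyl]zinc | CCCCC[C@H](OCc1ccccc1)CCCCC[Zn]CCCCC[C@@H](OCc1ccccc1)CCCCC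
F5 | step 5 | (S)-1-[(tert-butyldimethylsilyl)oxy]undecan-6-ol | CCCCC[C@H](O)CCCCCO[Si](C)(C)C(C)(C)C
F6 | step 5 | {[(6S)-6-(benzyloxy)undecyl]oxy}(tert-butyl)dimethylsilane | CCCCC[C@H](OCc1ccccc1)CCCCCO[Si](C)(C)C(C)(C)C
F7 | step 5 | (S)-6-(benzyloxy)undecan-1-ol | CCCCC[C@H](OCc1ccccc1)CCCCCO
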